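**Strategy.** The dihydrofuran ring is closed last at the O1–C2 bond. The precursor is an open-chain syn-chlorohydrin in which O1 is still masked as the aryl ester of the side-chain acid. Mild base triggers an O→O acyl shift from O1 to the C3 carbinol oxygen; the phenoxide thus unmasked displaces the allylic chloride at C2 (5-exo-tet, inversion), giving the 2,3-trans ring and the C3 ester in one operation. The step exploits the vicinal C2–O1/C3–O pair beside the isopropenyl group: both stereocentres come from one asymmetric γ-chloroallylboration of a salicylaldehyde ester, and the acid is never activated at the hindered C3 alcohol.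

Key step: step 7

Assumption (remark on the chemistry): the facial sense of the Ipc2B reagent is taken from the usual Ipc2B allylboration model, in which the reagent made from (+)-Ipc2BOMe [Ipc from (−)-α-pinene] adds to the re face of the aldehyde; if the sense proves opposite, (−)-Ipc2BOMe is used instead.

**Route**

Step 1
Reactants: 1 but-2-yn-1-ol
Product: 2 (Z)-2-(tributylstannyl)but-2-en-1-ol
Conditions: Bu3SnH (1.05 equiv), [Cp*RuCl]4 (1.25 mol%), CH2Cl2, rt
Reagents that add atoms: tributyltin hydride, CCCC[SnH](CCCC)CCCC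
Why: Hydroxyl-directed Ru-catalysed trans-hydrostannation of a propargylic alcohol should put tin on the alkyne carbon next to CH2OH and hydrogen on the distal carbon from the opposite face, so that Sn is cis to CH3 (Z), which fixes the later angelate-type geometry.

Step 2
Reactants: 2 (Z)-2-(tributylstannyl)but-2-en-1-ol
Product: 4 (Z)-2-(hydroxymethyl)but-2-enoic acid, via dilithio alkoxide 3 (not isolated)
Conditions: MeLi (2.2 equiv), THF, −78 °C; CO2, −78 °C to rt; aq. HCl
Reagents that add atoms: carbon dioxide, O=C=O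
Why: Tin–lithium exchange on the lithium alkoxide should give a configurationally stable alkenyllithium that is carboxylated with retention, so CO2H ends cis to CH3 (Z).

Step 3
Reactants: 4 (Z)-2-(hydroxymethyl)but-2-enoic acid
Product: 5 (Z)-2-(acetoxymethyl)but-2-enoic acid
Conditions: AcCl (1.5 equiv), CH2Cl2, 0 °C to rt; then H2O
Reagents that add atoms: acetyl chloride, CC(=O)Cl
Why: O-Acetylation of the primary allylic alcohol by an acyl chloride without base or nucleophilic catalyst should avoid conjugate addition (Z to E isomerisation) and SN2′ chemistry at the enoate.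

Step 4
Reactants: 6 1-(4-hydroxy-2-methoxyphenyl)ethanone
Product: 8 5-acetyl-2-hydroxy-4-methoxybenzaldehyde, via aryl aldimine 7 (not isolated)
Conditions: (CH2)6N4 (2 equiv), TFA, 85 °C; then aq. HCl, 60 °C
Reagents that add atoms: hexamethylenetetramine, C1N2CN3CN1CN(C2)C3; water, O
Why: Duff reaction: the iminium electrophile should attack ortho to the phenol, where the para position is blocked by acetyl and the site para to OMe is preferred over the one flanked by OH and OMe; hydrolysis of aldimine 7 then gives the aldehyde.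

Step 5
Reactants: 5 (Z)-2-(acetoxymethyl)but-2-enoic acid; 8 5-acetyl-2-hydroxy-4-methoxybenzaldehyde
Product: 10 4-acetyl-2-formyl-5-methoxyphenyl (Z)-2-(acetoxymethyl)but-2-enoate, via mixed anhydride 9 (not isolated)
Conditions: 2,4,6-Cl3C6H2COCl, Et3N, THF, 0 °C; then 8, Et3N, toluene, rt to 40 °C (no DMAP)
Reagents that add atoms: none
Why: Yamaguchi mixed-anhydride esterification: the triethylammonium phenoxide of 8 should attack the less hindered enoyl carbonyl of 9, and leaving out DMAP avoids the addition–elimination that isomerises angelate-type acyl groups or expels the allylic acetate.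

Step 6
Reactants: 10 4-acetyl-2-formyl-5-methoxyphenyl (Z)-2-(acetoxymethyl)but-2-enoate; 11 3-chloro-2-methylprop-1-ene
Product: 14 4-acetyl-2-[(1S,2S)-2-chloro-1-hydroxy-3-methylbut-3-en-1-yl]-5-methoxyphenyl (Z)-2-(acetoxymethyl)but-2-enoate, via chloroallylborane 12 (not isolated), via borinate adduct 13 (not isolated)
Conditions: 11, (+)-Ipc2BOMe, LiN(c-C6H11)2, THF–Et2O, −95 °C; BF3·OEt2; then 10, −95 °C; pH 7 buffer, 0 °C
Reagents that add atoms: none
Why: Asymmetric γ-chloroallylboration: borane 12 (from in-flask trapping of lithiated 11 and BF3-induced loss of methoxide) should add through a Zimmerman–Traxler chair with aryl equatorial and the (Z)-chlorine axial to give the syn chlorohydrin, the Ipc groups directing re-face attack to set 1S,2S (the later C3 and C2); ketone and esters should be inert at −95 °C, and any O→O acyl shift during work-up only anticipates step 7.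

Step 7
Reactants: 14 4-acetyl-2-[(1S,2S)-2-chloro-1-hydroxy-3-methylbut-3-en-1-yl]-5-methoxyphenyl (Z)-2-(acetoxymethyl)but-2-enoate
Product: 16 (2R,3S)-5-acetyl-6-methoxy-2-(prop-1-en-2-yl)-2,3-dihydro-1-benzofuran-3-yl (Z)-2-(acetoxymethyl)but-2-enoate, via phenol ester 15 (not isolated)
Conditions: K2CO3 (2 equiv), MeCN (0.01 M), 0 °C to rt
Reagents that add atoms: none
Why: Carbonate promotes an intramolecular O→O acyl shift through a six-membered tetrahedral intermediate (carbinol oxygen onto the activated aryl ester, driven by release of the acidic para-acetylphenol) to give 15, whose phenoxide then displaces the allylic chloride at C2 in an intramolecular Williamson SN2 reaction. The closest known reaction types are the phenol-to-benzylic acyl migration of O-acyl salicyl alcohols and the phenoxide 5-exo-tet etherification used for 2,3-dihydrobenzofurans. The ring O1–C2–C3–C3a–C7a is closed at O1–C2 in the 5-exo-tet mode. C2 is inverted stereospecifically (2S chloride to 2R ether), so the syn chlorohydrin gives the 2,3-trans ring, while C3 keeps its configuration because only the acyl carbon, never the C3–O bond, reacts. The step needs acyl shift before oxirane closure and SN2 at C2 before SN2′ or attack on the acetoxymethyl-enoate: the weak base leaves the carbinol essentially un-ionised yet able to attack the neighbouring active ester, the phenoxide is born next to C2 only after the shift, and high dilution disfavours intermolecular attack on the side chain.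

**Compound list**

1 | but-2-yn-1-ol | CC#CCO | starting material
2 | (Z)-2-(tributylstannyl)but-2-en-1-ol | C/C=C(/CO)[Sn](CCCC)(CCCC)CCCC | intermediate
3 | lithium (E)-2-lithiobut-2-en-1-olate | C/C=C(/CO[Li])[Li] | intermediate
4 | (Z)-2-(hydroxymethyl)but-2-enoic acid | C/C=C(/CO)C(=O)O | intermediate
5 | (Z)-2-(acetoxymethyl)but-2-enoic acid | C/C=C(/COC(C)=O)C(=O)O | intermediate
6 | 1-(4-hydroxy-2-methoxyphenyl)ethanone | CC(=O)c1ccc(O)cc1OC | starting material
7 | 1-[4-hydroxy-5-(iminomethyl)-2-methoxyphenyl]ethanone | CC(=O)c1cc(C=N)c(O)cc1OC | intermediate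
8 | 5-acetyl-2-hydroxy-4-methoxybenzaldehyde | CC(=O)c1cc(C=O)c(O)cc1OC | intermediate
9 | (Z)-2-(acetoxymethyl)but-2-enoic 2,4,6-trichlorobenzoic anhydride | C/C=C(/COC(C)=O)C(=O)OC(=O)c1c(Cl)cc(Cl)cc1Cl | intermediate
10 | 4-acetyl-2-formyl-5-methoxyphenyl (Z)-2-(acetoxymethyl)but-2-enoate | C/C=C(/COC(C)=O)C(=O)Oc1cc(OC)c(C(C)=O)cc1C=O | intermediate
11 | 3-chloro-2-methylprop-1-ene | C=C(C)CCl | starting material
12 | (Z)-(3-chloro-2-methylprop-2-en-1-yl)diisopinocampheylborane [Ipc from (−)-α-pinene] | Cl/C=C(C)\CB([C@H]1C[C@H]2C[C@@H]([C@@H]1C)C2(C)C)[C@H]3C[C@H]4C[C@@H]([C@@H]3C)C4(C)C | intermediate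
13 | diisopinocampheylborinate of 14 | C=C(C)[C@H](Cl)[C@@H](OB([C@H]1C[C@H]2C[C@@H]([C@@H]1C)C2(C)C)[C@H]3C[C@H]4C[C@@H]([C@@H]3C)C4(C)C)c5cc(C(C)=O)c(OC)cc5OC(=O)/C(=C\C)COC(C)=O | intermediate
14 | 4-acetyl-2-[(1S,2S)-2-chloro-1-hydroxy-3-methylbut-3-en-1-yl]-5-methoxyphenyl (Z)-2-(acetoxymethyl)but-2-enoate | C=C(C)[C@H](Cl)[C@@H](O)c1cc(C(C)=O)c(OC)cc1OC(=O)/C(=C\C)COC(C)=O | intermediate
15 | (1S,2S)-1-(5-acetyl-2-hydroxy-4-methoxyphenyl)-2-chloro-3-methylbut-3-en-1-yl (Z)-2-(acetoxymethyl)but-2-enoate | C=C(C)[C@H](Cl)[C@@H](OC(=O)/C(=C\C)COC(C)=O)c1cc(C(C)=O)c(OC)cc1O | intermediate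
16 | (2R,3S)-5-acetyl-6-methoxy-2-(prop-1-en-2-yl)-2,3-dihydro-1-benzofuran-3-yl (Z)-2-(acetoxymethyl)but-2-enoate | C=C(C)[C@H]1Oc2cc(OC)c(C(C)=O)cc2[C@@H]1OC(=O)/C(=C\C)COC(C)=O | target

**Step count and risks**

Total steps: 7. Longest linear sequence: 6 steps (1 → 2 → 4 → 5 → 10 → 14 → 16).

Risk 1, step 6. The Z geometry of borane 12 may be lost on the 2-methyl-substituted allyl system, which erodes syn selectivity and later the trans ring. Facial control may be incomplete, and the activated aryl ester may shift or be cleaved during addition and work-up. The fallback sets out from 8 and comes back at 16; it makes the ring by a stereoconvergent Pd route before the side chain is present. 8 is silylated (TIPSCl, imidazole, DMF) to the TIPS ether F1. Chloroallylboration with 12 as in step 6 gives, through the borinate F2, the silyl chlorohydrin F3; any anti isomer is carried along. DBU in CH2Cl2 closes F3 to the vinyl oxirane F4 (cis from the syn adduct). TBAF, then Pd(PPh3)4 (5 mol%) in THF at 0 °C free the phenol oxirane F5 (not isolated) and ionise it to a π-allyl complex that the phenoxide closes at C2 (Tsuji–Trost etherification). This is net retention from the cis-oxirane, and π–σ–π exchange through the CH2 terminus should let a C2-epimeric oxirane converge on the trans ring, giving the hydroxy dihydrobenzofuran F6. F6 is acylated with mixed anhydride 9 (Et3N, toluene, 80 °C, no DMAP) to 16.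

Risk 2, step 7 (key step). Oxirane closure by the carbinol oxygen, or attack of phenoxide or carbonate on the acetoxymethyl-enoate (SN2′ loss of acetate), may outrun the acyl shift and the 5-exo-tet closure. The fallback sets out from 8 and comes back at 15; it puts the ester on the carbinol intermolecularly, so that no free alkoxide and no acyl shift are needed. 8 is converted to the TBS ether F7 (TBSCl, imidazole). Chloroallylboration with 12 gives, through the borinate F8, the silyl chlorohydrin F9. The carbinol of F9 is acylated with 9 (Et3N, toluene, 60–80 °C, no DMAP) to the ester F10. TBAF buffered with AcOH in THF at 0 °C removes the silyl group to give 15 as its phenoxide, which should close to 16 as in step 7.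

Risk 3, step 2. Tin–lithium exchange may be incomplete, and the dilithio species may be protonated or aggregate before carboxylation. The fallback sets out from 2 and comes back at 4. Pd-catalysed oxidative methoxycarbonylation of the stannane (Pd(OAc)2, Ph3As, benzoquinone, TFA, CO 1 atm, MeOH, rt), which should keep the alkene geometry, gives the methyl ester F11. LiOH in THF–H2O then gives 4.

**Further compounds**

F1 | step 6 | 1-{5-formyl-2-methoxy-4-[(triisopropylsilyl)oxy]phenyl}ethanone | CC(=O)c1cc(C=O)c(O[Si](C(C)C)(C(C)C)C(C)C)cc1OC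
F2 | step 6 | diisopinocampheylborinate of F3 | C=C(C)[C@H](Cl)[C@@H](OB([C@H]1C[C@H]2C[C@@H]([C@@H]1C)C2(C)C)[C@H]3C[C@H]4C[C@@H]([C@@H]3C)C4(C)C)c5cc(C(C)=O)c(OC)cc5O[Si](C(C)C)(C(C)C)C(C)C
F3 | step 6 | 1-{5-[(1S,2S)-2-chloro-1-hydroxy-3-methylbut-3-en-1-yl]-2-methoxy-4-[(triisopropylsilyl)oxy]phenyl}ethanone | C=C(C)[C@H](Cl)[C@@H](O)c1cc(C(C)=O)c(OC)cc1O[Si](C(C)C)(C(C)C)C(C)C
F4 | step 6 | 1-{2-methoxy-5-[(2S,3R)-3-(prop-1-en-2-yl)oxiran-2-yl]-4-[(triisopropylsilyl)oxy]phenyl}ethanone | C=C(C)[C@H]1O[C@H]1c2cc(C(C)=O)c(OC)cc2O[Si](C(C)C)(C(C)C)C(C)C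
F5 | step 6 | 1-{4-hydroxy-2-methoxy-5-[(2S,3R)-3-(prop-1-en-2-yl)oxiran-2-yl]phenyl}ethanone | C=C(C)[C@H]1O[C@H]1c2cc(C(C)=O)c(OC)cc2O
F6 | step 6 | 1-[(2R,3S)-3-hydroxy-6-methoxy-2-(prop-1-en-2-yl)-2,3-dihydro-1-benzofuran-5-yl]ethanone | C=C(C)[C@H]1Oc2cc(OC)c(C(C)=O)cc2[C@@H]1O
F7 | step 7 | 1-{4-[(tert-butyldimethylsilyl)oxy]-5-formyl-2-methoxyphenyl}ethanone | CC(=O)c1cc(C=O)c(O[Si](C)(C)C(C)(C)C)cc1OC
F8 | step 7 | diisopinocampheylborinate of F9 | C=C(C)[C@H](Cl)[C@@H](OB([C@H]1C[C@H]2C[C@@H]([C@@H]1C)C2(C)C)[C@H]3C[C@H]4C[C@@H]([C@@H]3C)C4(C)C)c5cc(C(C)=O)c(OC)cc5O[Si](C)(C)C(C)(C)C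
F9 | step 7 | 1-{4-[(tert-butyldimethylsilyl)oxy]-5-[(1S,2S)-2-chloro-1-hydroxy-3-methylbut-3-en-1-yl]-2-methoxyphenyl}ethanone | C=C(C)[C@H](Cl)[C@@H](O)c1cc(C(C)=O)c(OC)cc1O[Si](C)(C)C(C)(C)C
F10 | step 7 | (1S,2S)-1-{5-acetyl-2-[(tert-butyldimethylsilyl)oxy]-4-methoxyphenyl}-2-chloro-3-methylbut-3-en-1-yl (Z)-2-(acetoxymethyl)but-2-enoate | C=C(C)[C@H](Cl)[C@@H](OC(=O)/C(=C\C)COC(C)=O)c1cc(C(C)=O)c(OC)cc1O[Si](C)(C)C(C)(C)C
F11 | step 2 | methyl (Z)-2-(hydroxymethyl)but-2-enoate | C/C=C(/CO)C(=O)OC
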